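## Analysis of the target

Target 13, 7-hydroxy-3-(4-hydroxyphenyl)-6,8-bis(3-methylbut-2-en-1-yl)-4H-chromen-4-one (6,8-diprenyldaidzein), is an isoflavone: a benzene ring A fused to a 4-pyranone ring C, with ring B, a 4-hydroxyphenyl group, on C3. It has no stereocentre and no stereogenic double bond, because each prenyl alkene ends in two methyl groups, so the problem is one of regiochemistry and functional-group tolerance only. Ring A is substituted at every carbon but C5: O1 at C8a, prenyl at C8, hydroxyl at C7, prenyl at C6 and the carbonyl carbon C4 at C4a. The sensitive groups are the two trisubstituted alkenes, which do not survive oxidants or hydrogenation and which, lying ortho to the C7 hydroxyl, close to 2,2-dimethylchroman rings under acid; C2 of ring C is in addition an electrophilic centre at which strong base opens the pyranone. The difficulty is to place prenyl groups at C6 and C8 and none at C3' or C5' of ring B, which are also ortho to a phenol, and to build ring C without a step that the alkenes cannot stand. The plan rests on the C2–C3 unit of ring C: C3 carries the para-oxygenated ring B and C2 is a bare CH bound to O1, the pattern left when an electron-rich aryl group shifts from the benzylic carbon of a chalcone to its neighbour and the C8a oxygen closes onto the carbon it has left. It rests further on C6 and C8 being the two positions of a 2,4-dioxygenated acetophenone ring that halogenate, so that C–Br bonds can hold the places of the prenyl groups while ring C is made.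

## Retrosynthetic reasoning

**13 to 12.** The first cut is at the two O–CH2 bonds of acetal protecting groups, which leads from 13 to its bis(methoxymethyl) ether 12. The C7 hydroxyl lies between two prenyl groups, so the last step must be a mild solvolysis. Hydrogenolysis would saturate the alkenes and a strong Lewis acid would cyclise them, and an acetal that leaves in dilute acid avoids both.

**12 to 10 and 11.** The C6–C1'' and C8–C1'' bonds, the aryl–CH2 bonds of the two prenyl groups, are cut next, giving dibromide 10 and prenylstannane 11. The cut is made here because the prenyl alkenes cannot pass through the oxidation that builds ring C, so they must enter after it. The forward reaction is a twofold palladium-catalysed coupling that has to deliver the allyl unit through its CH2 end at two hindered positions.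

**10 to 9.** The two acetal O–CH2 bonds of 10 are cut to give diphenol 9. The forward step is a plain O-alkylation, placed at the dibromide stage so that no later step needs to touch a benzyl ether.

**9 to 8.** The two benzyl O–CH2 bonds are restored, leading to dibenzyl ether 8. Benzyl ethers are wanted earlier because they survive the base of the condensation and the oxidant and acid of the ring-forming step. They cannot be removed once the prenyl groups are present, which is why the change of protecting group happens before the coupling.

**8 to 6, through 7.** This is the central disconnection. Ring C is opened at O1–C2, which gives the open-chain dimethyl acetal 7, and ring B is moved back from C3 to C2, which gives chalcone 6. The bonds cut are O1–C2 and C3–C1'. The gain is that the whole carbon skeleton of the isoflavone comes from a chalcone that one condensation assembles. The forward reaction has to make the aryl group migrate instead of letting the phenol oxygen close a ring on the unrearranged chain.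

**6 to 4 and 5.** The Cα=Cβ double bond of 6 (the future C3–C2 bond) is cut by a retro-aldol condensation, giving methyl ketone 4 and aldehyde 5. The aldehyde cannot enolise, so only one crossed product is possible, and the E alkene is the stable one.

**4 to 2 and 3.** The benzyl–O4 bond is cut, giving dibromoketone 2 and benzyl bromide 3. The forward alkylation must distinguish the two hydroxyl groups of 2, which differ in acidity and in hydrogen bonding to the carbonyl group.

**2 to 1.** Both C–Br bonds are cut, leading to ketone 1. At this stage only ring A exists, so the halogens can go nowhere but to C3 and C5 of the acetophenone, the future C8 and C6. Ring B, which would compete in any late halogenation, is not yet in the molecule.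

## Alternatives that were turned down

**Alternative 1:** Ring A is taken apart into two open-chain pieces, the diazoketone A2, (3E)-1-diazo-7-methylocta-3,6-dien-2-one, and the silyloxyalkyne A3, triisopropyl[(5-methylhex-4-en-1-yn-1-yl)oxy]silane. In the forward key step, irradiation of A2 triggers a Wolff rearrangement, and the ketene formed adds to A3 in a [2+2] fashion. The cyclobutenone opens in a four-electron step and closes again in a six-electron electrocyclisation, forming C7–C8, C4a–C8a and C6–C7 and giving the phenol A1, 2,6-bis(3-methylbut-2-en-1-yl)-3-[(triisopropylsilyl)oxy]phenol.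
- For it: the connectivity of A2 and A3 fixes both prenyl groups on ring A beyond doubt, with no question of linear against branched allyl transfer and no tin or thallium. On this point it is stronger than the chosen route.
- Against it: A1 is only ring A. Ring C and ring B are still to come, by acylation at C4a and insertion of the C2 carbon. These are steps run under Lewis or Brønsted acid on a phenol that has a prenyl group on each side, exactly where chroman formation is to be feared. A2 has a doubly allylic CH2 group that can slip into conjugation, and A2 and A3 each need several steps.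
- Comparison: the count comes out well above that of the chosen route. The chosen route offers a start from cheap aromatic compounds and keeps the prenyl groups away from every harsh step.

**Alternative 2:** The C6–C1'' and C8–C1'' bonds are cut as the key disconnection, leading to the diiodide A5, 6,8-diiodo-7-(methoxymethoxy)-3-[4-(methoxymethoxy)phenyl]-4H-chromen-4-one. In the forward step A5 and two equivalents of stannane 11 couple under a zerovalent palladium catalyst to give A4, 7-(methoxymethoxy)-3-[4-(methoxymethoxy)phenyl]-6,8-bis(3-methylbut-2-en-1-yl)-4H-chromen-4-one, which is the same compound as 12.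
- For it: C–I bonds add to palladium more easily than C–Br bonds, so the coupling could run at lower temperature. If A5 could be had by iodination of the purchasable isoflavone A6, 7-hydroxy-3-(4-hydroxyphenyl)-4H-chromen-4-one (daidzein), the route would be about half as long as the chosen one. On both points it is as strong or stronger.
- Against it: A6 has four positions ortho to a phenol. Those of ring B (C3', C5') belong to an ordinary phenol, while those of ring A (C6, C8) belong to a phenol conjugated to the C4 carbonyl and so less electron-rich. Nothing in the structure secures clean 6,8-diiodination. If A5 has to be built from an iodinated ring A ketone, ring C must be made anyway, and the plan becomes the chosen one with weaker carbon–halogen bonds carried through more steps.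
- Comparison: the chosen route contains the same coupling as its step 7. What it adds is certainty about where the halogens stand, because they are introduced before ring B exists.

**Alternative 3:** Ring A is cut at C5–C6 and C4a–C8a into the diene A8, 1-methoxy-2,4-bis(3-methylbut-2-en-1-yl)-1,3-bis[(trimethylsilyl)oxy]buta-1,3-diene, and the ethynyl ketone A9, (1E)-1-methoxy-2-[4-(methoxymethoxy)phenyl]pent-1-en-4-yn-3-one. On heating, the nucleophilic end of A8 adds to the alkyne terminus of A9 and the ring closes at the carbon next to the carbonyl group. Loss of the methoxy group and of the silyl groups on work-up gives the aromatic ketone A7, (E)-1-[2,4-dihydroxy-3,5-bis(3-methylbut-2-en-1-yl)phenyl]-3-methoxy-2-[4-(methoxymethoxy)phenyl]prop-2-en-1-one, whose C2 hydroxyl then closes ring C.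
- For it: the plan is convergent, needs no heavy metal, and puts the prenyl groups in by enolate alkylation, where their linear form is certain. In convergence and in freedom from thallium and tin it is stronger.
- Against it: A8 is substituted at both reacting ends and at C2, which slows the cycloaddition, and it is sensitive to moisture. A9 has two electrophilic sites, the alkyne and the methoxy-enone, so the diene may add at the wrong one. A8 and A9 each take four or five steps, and the closure of ring C and the final deprotection still run on a prenylated phenol.
- Comparison: the chosen route is shorter in its longest line and places its one demanding step on a substrate without alkenes other than the reacting enone.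

Key step: step 4

Assumption: stannane 11 is taken as a purchasable reagent; intermediate 7 is formed racemic and its stereocentre is removed in the same step, so no stereocontrol is planned anywhere.

## Route

Step 1
Reactants: 1 resacetophenone, 1-(2,4-dihydroxyphenyl)ethan-1-one
Product: 2 dibromoketone 1-(3,5-dibromo-2,4-dihydroxyphenyl)ethan-1-one
Conditions: Br2 (2.1 equiv), AcOH, rt
Reagents that add atoms: bromine, BrBr
Why: Electrophilic aromatic bromination; C3 and C5 are the only free positions ortho or para to both hydroxyl groups, so two equivalents of bromine should substitute there and leave C6 and the acetyl methyl group alone.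

Step 2
Reactants: 2 dibromoketone 1-(3,5-dibromo-2,4-dihydroxyphenyl)ethan-1-one; 3 benzyl bromide
Product: 4 benzyl ether 1-[4-(benzyloxy)-3,5-dibromo-2-hydroxyphenyl]ethan-1-one
Conditions: 3 (1.05 equiv), K2CO3 (1.2 equiv), DMF, 50 °C
Reagents that add atoms: none
Why: Williamson ether synthesis; the C4 hydroxyl, acidified by two ortho bromines and the para acetyl group, is deprotonated first, while the C2 hydroxyl stays held in a hydrogen bond to the carbonyl oxygen, so one equivalent of 3 should alkylate O4 only.

Step 3
Reactants: 4 benzyl ether 1-[4-(benzyloxy)-3,5-dibromo-2-hydroxyphenyl]ethan-1-one; 5 aldehyde 4-(benzyloxy)benzaldehyde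
Product: 6 chalcone (E)-1-[4-(benzyloxy)-3,5-dibromo-2-hydroxyphenyl]-3-[4-(benzyloxy)phenyl]prop-2-en-1-one
Conditions: KOH (50% aq.), EtOH/THF, rt; then aq. HCl to pH 3
Reagents that add atoms: none
Why: Claisen–Schmidt condensation (crossed aldol addition, then E1cB loss of water) between the methyl ketone enolate and an aldehyde that cannot enolise; the E alkene is the thermodynamic product of the elimination. The benzyl ethers and aryl bromides are inert to aqueous base at room temperature, and the phenoxide next to a bromine is too weak a nucleophile to close a flavanone ring to any extent.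

Step 4
Reactants: 6 chalcone (E)-1-[4-(benzyloxy)-3,5-dibromo-2-hydroxyphenyl]-3-[4-(benzyloxy)phenyl]prop-2-en-1-one
Product: 8 isoflavone 7-(benzyloxy)-3-[4-(benzyloxy)phenyl]-6,8-dibromo-4H-chromen-4-one, via rearranged dimethyl acetal 7 (not isolated)
Conditions: Tl(NO3)3·3H2O (1.2 equiv), MeOH/CH(OMe)3/CH2Cl2, rt; then 10% aq. HCl, 55 °C
Reagents that add atoms: none
Why: This is the oxidative rearrangement of a 2'-hydroxychalcone to an isoflavone by Tl(NO3)3 in methanol, a known reaction type. The trivalent thallium electrophile and methanol add across the enone so that thallium binds the carbon next to the carbonyl group (future C3) and the methoxy group the benzylic carbon (future C2), the site that the para-benzyloxy group best enables to carry positive charge. The C–Tl bond then ionises with reduction to monovalent thallium while ring B bridges as a phenonium ion and moves from C2 to C3 (new C3–C1' bond), and the methoxy-stabilised cation left at C2 is captured by methanol to give acetal 7, whose two methoxy groups come from the solvent. On addition of HCl, 7 loses methanol to an oxocarbenium ion, the phenol oxygen on C8a attacks C2 in a 6-exo-trig closure (new O1–C2 bond), and a second loss of methanol sets the C2=C3 double bond of ring C. The stereocentre at C3 of 7 is formed racemic and disappears in this elimination, so there is nothing to control. The selectivity needed is aryl migration in preference to attack of the phenol oxygen on the thallated chain, which would close an aurone or a flavone; the electron-rich ring B, the large excess of methanol as competing nucleophile and the low nucleophilicity of the hydrogen-bonded phenol next to a bromine all favour migration. Ring A is deactivated by two bromines and the acyl group and the molecule holds no alkene besides the enone, so the oxidant has no second site of attack.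

Step 5
Reactants: 8 isoflavone 7-(benzyloxy)-3-[4-(benzyloxy)phenyl]-6,8-dibromo-4H-chromen-4-one
Product: 9 dibromodaidzein 6,8-dibromo-7-hydroxy-3-(4-hydroxyphenyl)-4H-chromen-4-one
Conditions: BCl3 (6 equiv), C6HMe5 (6 equiv), CH2Cl2, −78 → 0 °C; then MeOH, H2O
Reagents that add atoms: none
Why: Lewis acid cleavage of aryl benzyl ethers; BCl3 binds the ether oxygen and the benzyl cation is passed to pentamethylbenzene in a Friedel–Crafts trap, which keeps it from alkylating the phenol rings. Hydrogenolysis is not used because it would also cleave the C–Br bonds.

Step 6
Reactants: 9 dibromodaidzein 6,8-dibromo-7-hydroxy-3-(4-hydroxyphenyl)-4H-chromen-4-one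
Product: 10 bis-acetal 6,8-dibromo-7-(methoxymethoxy)-3-[4-(methoxymethoxy)phenyl]-4H-chromen-4-one
Conditions: MOMCl (3 equiv), K2CO3 (4 equiv), DMF, 0 °C → rt
Reagents that add atoms: chloromethyl methyl ether, COCCl
Why: O-Alkylation of both phenoxides with a very reactive α-chloro ether; even the hindered and weakly nucleophilic C7 phenoxide between two bromines should react with this electrophile. The acetals can later be removed under conditions much milder than any debenzylation.

Step 7
Reactants: 10 bis-acetal 6,8-dibromo-7-(methoxymethoxy)-3-[4-(methoxymethoxy)phenyl]-4H-chromen-4-one; 11 prenylstannane tributyl(3-methylbut-2-en-1-yl)stannane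
Product: 12 diprenyl bis-acetal 7-(methoxymethoxy)-3-[4-(methoxymethoxy)phenyl]-6,8-bis(3-methylbut-2-en-1-yl)-4H-chromen-4-one
Conditions: Pd(PPh3)4 (10 mol %), 11 (3 equiv), DMF (degassed), 100 °C
Reagents that add atoms: none
Why: Twofold Stille coupling: zerovalent palladium inserts into each C–Br bond, the allyl group passes from tin to palladium, and reductive elimination forms the aryl–CH2 bond. The allylpalladium intermediate is expected to couple at its less hindered CH2 end, which gives the linear prenyl group at C6 and at C8; the acetals and the pyranone are inert under these neutral conditions.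

Step 8
Reactants: 12 diprenyl bis-acetal 7-(methoxymethoxy)-3-[4-(methoxymethoxy)phenyl]-6,8-bis(3-methylbut-2-en-1-yl)-4H-chromen-4-one
Product: 13 target 7-hydroxy-3-(4-hydroxyphenyl)-6,8-bis(3-methylbut-2-en-1-yl)-4H-chromen-4-one
Conditions: HCl (0.5 M in MeOH), MeOH/THF, 40 °C
Reagents that add atoms: none
Why: Acid-catalysed acetal exchange: the acetal oxygen is protonated, the phenol leaves, and methanol takes up the methoxymethyl cation as dimethoxymethane. Aryl acetals of this kind should solvolyse faster than a trisubstituted alkene is protonated, so brief treatment with dilute acid should free both phenols without closing a chroman ring.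

## Compound list

1 | 1-(2,4-dihydroxyphenyl)ethan-1-one (resacetophenone) | CC(=O)c1ccc(O)cc1O | starting material
2 | 1-(3,5-dibromo-2,4-dihydroxyphenyl)ethan-1-one | CC(=O)c1cc(Br)c(O)c(Br)c1O | intermediate
3 | benzyl bromide | BrCc1ccccc1 | starting material
4 | 1-[4-(benzyloxy)-3,5-dibromo-2-hydroxyphenyl]ethan-1-one | CC(=O)c1cc(Br)c(OCc2ccccc2)c(Br)c1O | intermediate
5 | 4-(benzyloxy)benzaldehyde | O=Cc1ccc(OCc2ccccc2)cc1 | starting material
6 | (E)-1-[4-(benzyloxy)-3,5-dibromo-2-hydroxyphenyl]-3-[4-(benzyloxy)phenyl]prop-2-en-1-one | O=C(/C=C/c1ccc(OCc2ccccc2)cc1)c1cc(Br)c(OCc2ccccc2)c(Br)c1O | intermediate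
7 | 1-[4-(benzyloxy)-3,5-dibromo-2-hydroxyphenyl]-2-[4-(benzyloxy)phenyl]-3,3-dimethoxypropan-1-one (racemic, not isolated) | COC(OC)C(c1ccc(OCc2ccccc2)cc1)C(=O)c1cc(Br)c(OCc2ccccc2)c(Br)c1O | intermediate
8 | 7-(benzyloxy)-3-[4-(benzyloxy)phenyl]-6,8-dibromo-4H-chromen-4-one | O=c1c(-c2ccc(OCc3ccccc3)cc2)coc2c(Br)c(OCc3ccccc3)c(Br)cc12 | intermediate
9 | 6,8-dibromo-7-hydroxy-3-(4-hydroxyphenyl)-4H-chromen-4-one | O=c1c(-c2ccc(O)cc2)coc2c(Br)c(O)c(Br)cc12 | intermediate
10 | 6,8-dibromo-7-(methoxymethoxy)-3-[4-(methoxymethoxy)phenyl]-4H-chromen-4-one | COCOc1ccc(-c2coc3c(Br)c(OCOC)c(Br)cc3c2=O)cc1 | intermediate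
11 | tributyl(3-methylbut-2-en-1-yl)stannane | CCCC[Sn](CCCC)(CCCC)CC=C(C)C | starting material
12 | 7-(methoxymethoxy)-3-[4-(methoxymethoxy)phenyl]-6,8-bis(3-methylbut-2-en-1-yl)-4H-chromen-4-one | COCOc1ccc(-c2coc3c(CC=C(C)C)c(OCOC)c(CC=C(C)C)cc3c2=O)cc1 | intermediate
13 | 7-hydroxy-3-(4-hydroxyphenyl)-6,8-bis(3-methylbut-2-en-1-yl)-4H-chromen-4-one | CC(C)=CCc1cc2c(=O)c(-c3ccc(O)cc3)coc2c(CC=C(C)C)c1O | target

## Step count and least certain steps

Total step count: 8. Longest linear sequence: 8 steps, from 1 to 13; compounds 3, 5 and 11 enter as purchased materials.

**Step 4 (key step).** The phenol oxygen may close onto the oxidised chain before ring B has moved, which gives a five-membered ring. The conversion may stop short because chalcone 6 dissolves poorly in methanol. The thallium salt may also oxidise the phenol ring. The fallback gives up the aryl shift and makes the C3–C1' bond by cross-coupling, setting out from 4 and coming back at 8. Heating 4 with N,N-dimethylformamide dimethyl acetal should give the enaminone (E)-1-[4-(benzyloxy)-3,5-dibromo-2-hydroxyphenyl]-3-(dimethylamino)prop-2-en-1-one F1. Iodine in chloroform should then close ring C with loss of dimethylamine and iodinate C3, giving 7-(benzyloxy)-6,8-dibromo-3-iodo-4H-chromen-4-one F2. A Suzuki–Miyaura coupling of F2 with 4-(benzyloxy)phenylboronic acid (Pd(PPh3)4, Na2CO3, DME/H2O, 40 °C) should take place at the vinylic C–I bond, which adds to zerovalent palladium much faster than the two aryl C–Br bonds, and give 8.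

**Step 7.** The allyl group may be transferred through its substituted end, which puts a 1,1-dimethylallyl group on the ring. Oxidative addition at C8, which has an oxygen on each side, may be slow, so that the second coupling stays incomplete or the bromine is replaced by hydrogen. The fallback builds each prenyl group in two stages, setting out from 10 and coming back at 12. A twofold Stille coupling of 10 with tributyl(prop-2-en-1-yl)stannane, whose allyl group has two like ends, should give 7-(methoxymethoxy)-3-[4-(methoxymethoxy)phenyl]-6,8-di(prop-2-en-1-yl)-4H-chromen-4-one F3. Cross-metathesis of F3 with 2-methylbut-2-ene under the second-generation Grubbs catalyst RuCl2(=CHPh)(H2IMes)(PCy3) in CH2Cl2 at 40 °C should turn both allyl groups into prenyl groups and give 12.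

**Step 8.** A prenyl alkene may be protonated and captured by the freed C7 hydroxyl (ring closure to a chroman) or by methanol before both acetals are gone. The fallback uses a protecting group that leaves under base, setting out from 9 and coming back at 13. Acetylation of 9 (Ac2O, pyridine) should give 4-[7-(acetyloxy)-6,8-dibromo-4-oxo-4H-chromen-3-yl]phenyl acetate F4. The Stille coupling of F4 with 11 as in step 7 should give 4-[7-(acetyloxy)-6,8-bis(3-methylbut-2-en-1-yl)-4-oxo-4H-chromen-3-yl]phenyl acetate F5. Transesterification of F5 with K2CO3 in methanol at 0 °C should give 13 without any acid.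

**Step 2.** Alkylation may be slow at the phenoxide between two bromines, and it may then spread to the C2 oxygen or to both oxygens. The fallback reverses the order of the first two steps, setting out from 1 and coming back at 4. Benzylation of 1 with 3 (K2CO3, acetone, reflux), which is selective for the unhindered, non-chelated C4 hydroxyl, should give 1-[4-(benzyloxy)-2-hydroxyphenyl]ethan-1-one F6. Bromination of F6 with N-bromosuccinimide (2.1 equiv, MeCN, rt) at the two positions activated by both oxygens should give 4.

## Further compounds

F1 | step 4 | (E)-1-[4-(benzyloxy)-3,5-dibromo-2-hydroxyphenyl]-3-(dimethylamino)prop-2-en-1-one | CN(C)/C=C/C(=O)c1cc(Br)c(OCc2ccccc2)c(Br)c1O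
F2 | step 4 | 7-(benzyloxy)-6,8-dibromo-3-iodo-4H-chromen-4-one | O=c1c(I)coc2c(Br)c(OCc3ccccc3)c(Br)cc12
F3 | step 7 | 7-(methoxymethoxy)-3-[4-(methoxymethoxy)phenyl]-6,8-di(prop-2-en-1-yl)-4H-chromen-4-one | COCOc1ccc(-c2coc3c(CC=C)c(OCOC)c(CC=C)cc3c2=O)cc1
F4 | step 8 | 4-[7-(acetyloxy)-6,8-dibromo-4-oxo-4H-chromen-3-yl]phenyl acetate | CC(=O)Oc1ccc(-c2coc3c(Br)c(OC(C)=O)c(Br)cc3c2=O)cc1
F5 | step 8 | 4-[7-(acetyloxy)-6,8-bis(3-methylbut-2-en-1-yl)-4-oxo-4H-chromen-3-yl]phenyl acetate | CC(=O)Oc1ccc(-c2coc3c(CC=C(C)C)c(OC(C)=O)c(CC=C(C)C)cc3c2=O)cc1
F6 | step 2 | 1-[4-(benzyloxy)-2-hydroxyphenyl]ethan-1-one | CC(=O)c1ccc(OCc2ccccc2)cc1O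
A1 | alternative 1 | 2,6-bis(3-methylbut-2-en-1-yl)-3-[(triisopropylsilyl)oxy]phenol | CC(C)=CCc1ccc(O[Si](C(C)C)(C(C)C)C(C)C)c(CC=C(C)C)c1O
A2 | alternative 1 | (3E)-1-diazo-7-methylocta-3,6-dien-2-one | CC(C)=CC/C=C/C(=O)C=[N+]=[N-]
A3 | alternative 1 | triisopropyl[(5-methylhex-4-en-1-yn-1-yl)oxy]silane | CC(C)=CCC#CO[Si](C(C)C)(C(C)C)C(C)C
A4 | alternative 2 | 7-(methoxymethoxy)-3-[4-(methoxymethoxy)phenyl]-6,8-bis(3-methylbut-2-en-1-yl)-4H-chromen-4-one (identical with 12) | COCOc1ccc(-c2coc3c(CC=C(C)C)c(OCOC)c(CC=C(C)C)cc3c2=O)cc1
A5 | alternative 2 | 6,8-diiodo-7-(methoxymethoxy)-3-[4-(methoxymethoxy)phenyl]-4H-chromen-4-one | COCOc1ccc(-c2coc3c(I)c(OCOC)c(I)cc3c2=O)cc1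
A6 | alternative 2 | 7-hydroxy-3-(4-hydroxyphenyl)-4H-chromen-4-one (daidzein) | O=c1c(-c2ccc(O)cc2)coc2cc(O)ccc12
A7 | alternative 3 | (E)-1-[2,4-dihydroxy-3,5-bis(3-methylbut-2-en-1-yl)phenyl]-3-methoxy-2-[4-(methoxymethoxy)phenyl]prop-2-en-1-one | CO/C=C(\c1ccc(OCOC)cc1)C(=O)c1cc(CC=C(C)C)c(O)c(CC=C(C)C)c1O
A8 | alternative 3 | 1-methoxy-2,4-bis(3-methylbut-2-en-1-yl)-1,3-bis[(trimethylsilyl)oxy]buta-1,3-diene (geometry of the two enol ether double bonds not fixed) | COC(O[Si](C)(C)C)=C(CC=C(C)C)C(O[Si](C)(C)C)=CCC=C(C)C
A9 | alternative 3 | (1E)-1-methoxy-2-[4-(methoxymethoxy)phenyl]pent-1-en-4-yn-3-one | CO/C=C(\c1ccc(OCOC)cc1)C(=O)C#C
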